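**Retrosynthetic overview**
1. Kumbicin C ⇐ 2-methoxy-5-prenyl-3,6-di(indol-3-yl)-1,4-benzoquinone. The pyran ring closes last, by tautomerisation to an o-quinone methide and oxa-6π electrocyclisation, which also aromatises the central ring.
2. That prenylquinone ⇐ centrosymmetric 2,5-dimethoxy-3,6-di(indol-3-yl)-1,4-benzoquinone + a prenylstannane. One of the two equivalent methoxy groups is exchanged for prenyl (carbonyl allylation, [3,3] shift, loss of methoxide); this symmetry-breaking exchange is the key step.
3. The symmetric dimethoxyquinone ⇐ bromanil + two indoles (double addition–elimination through indole C3), then Br → OMe in the same flask.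
4. Ring order: both indoles and the six-membered carbocycle are bought; only the pyran ring is built.

Assumption: the target SMILES contains no stereocentre, so kumbicin C is achiral and no enantiocontrol is needed; the stereocentres of the transient intermediates 6 and 7 are racemic and are erased in 8.

**Step 1**
Reactants: 1 tetrabromo-1,4-benzoquinone (bromanil); 2 1H-indole
Product: 4 2,5-dimethoxy-3,6-di(1H-indol-3-yl)-1,4-benzoquinone, via dibromoquinone 3 (not isolated)
Conditions: 2 (2.1 equiv), Cs2CO3 (4 equiv), MeCN, rt, 4 h; then NaOMe (6 equiv), MeOH, 0 °C → rt, 2 h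
Reagents that add atoms: sodium methoxide, [Na+].[O-]C
Why: Indole attacks bromanil through C3 by vinylogous addition–elimination (SNV), and the first indolyl group deactivates the cross-ring carbonyl so the second indole enters para (2,5-pattern); the two remaining vinylogous acyl bromides of 3 are then displaced by methoxide in the same addition–elimination manner, as in the known one-flask hydrolysis of such dibromides.

**Step 2**
Reactants: 4 2,5-dimethoxy-3,6-di(1H-indol-3-yl)-1,4-benzoquinone; 5 tributyl(3-methylbut-2-en-1-yl)stannane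
Product: 8 2-methoxy-3,6-di(1H-indol-3-yl)-5-(3-methylbut-2-en-1-yl)-1,4-benzoquinone, via quinol stannyl ether 6 (not isolated), via stannyl dienol ether 7 (not isolated)
Conditions: BF3·OEt2 (2.5 equiv), CH2Cl2, −78 °C; 5 (1.05 equiv) added slowly; −78 → 0 °C
Reagents that add atoms: none
Why: Proposed new method: BF3 activates one of the two equivalent vinylogous-ester carbonyls of centrosymmetric 4 and the allylstannane adds to it through its γ-carbon (SE2′ carbonyl allylation) to give the strained 1,1-dimethylallyl quinol ether 6, whose 1,5-diene undergoes a fast oxy-Cope-type [3,3] shift that delivers the allyl unit, now linear after the second allylic inversion, to the more electrophilic and less hindered methoxy-bearing β-carbon (7), and 7 then expels Bu3SnOMe by E1cB to restore the quinone, so exactly one OMe is exchanged for prenyl and the symmetry is broken; a second exchange is suppressed because 7 is a non-electrophilic dienol ether until it collapses and 5 is limiting; the closest known reactions are the BF3/allylstannane prenylation of quinones at unsubstituted positions (1,2-addition then [3,3] shift) and the facile [3,3] rearrangement of 4-(1,1-dimethylallyl)quinols, extended here to an ipso carbon that carries a leaving group.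

**Step 3**
Reactants: 8 2-methoxy-3,6-di(1H-indol-3-yl)-5-(3-methylbut-2-en-1-yl)-1,4-benzoquinone
Product: 10 kumbicin C (5,8-di(1H-indol-3-yl)-7-methoxy-2,2-dimethyl-2H-chromen-6-ol), via o-quinone methide 9 (not isolated)
Conditions: pyridine, 110 °C, Ar, dark, 3 h
Reagents that add atoms: none
Why: Base-mediated vinylogous enolisation of the prenylquinone gives o-quinone methide 9, which closes by thermal oxa-6π electrocyclisation onto the only carbonyl adjacent to the side chain (the classical prenylquinone-to-chromenol isomerisation), driven by aromatisation of the central ring; no stereocentre is formed and no atom is lost.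

**Compound list**
1 | tetrabromo-1,4-benzoquinone (bromanil) | O=C1C(Br)=C(Br)C(=O)C(Br)=C1Br | starting material
2 | 1H-indole | c1ccc2[nH]ccc2c1 | starting material
3 | 2,5-dibromo-3,6-di(1H-indol-3-yl)cyclohexa-2,5-diene-1,4-dione | O=C1C(Br)=C(c2c[nH]c3ccccc23)C(=O)C(Br)=C1c1c[nH]c2ccccc12 | intermediate
4 | 2,5-dimethoxy-3,6-di(1H-indol-3-yl)cyclohexa-2,5-diene-1,4-dione (dimethyl ether of didemethylasterriquinone D) | O=C1C(OC)=C(c2c[nH]c3ccccc23)C(=O)C(OC)=C1c1c[nH]c2ccccc12 | intermediate
5 | tributyl(3-methylbut-2-en-1-yl)stannane | CCCC[Sn](CCCC)(CCCC)CC=C(C)C | starting material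
6 | 2,5-dimethoxy-3,6-di(1H-indol-3-yl)-4-(2-methylbut-3-en-2-yl)-4-[(tributylstannyl)oxy]cyclohexa-2,5-dien-1-one (racemic, BF3-complexed in the flask) | O=C1C(OC)=C(c2c[nH]c3ccccc23)C(O[Sn](CCCC)(CCCC)CCCC)(C(C)(C)C=C)C(OC)=C1c1c[nH]c2ccccc12 | intermediate
7 | 3,6-dimethoxy-2,5-di(1H-indol-3-yl)-6-(3-methylbut-2-en-1-yl)-4-[(tributylstannyl)oxy]cyclohexa-2,4-dien-1-one (racemic) | O=C1C(OC)(CC=C(C)C)C(c2c[nH]c3ccccc23)=C(O[Sn](CCCC)(CCCC)CCCC)C(OC)=C1c1c[nH]c2ccccc12 | intermediate
8 | 2-methoxy-3,6-di(1H-indol-3-yl)-5-(3-methylbut-2-en-1-yl)cyclohexa-2,5-diene-1,4-dione | O=C1C(CC=C(C)C)=C(c2c[nH]c3ccccc23)C(=O)C(OC)=C1c1c[nH]c2ccccc12 | intermediate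
9 | (6Z)-4-hydroxy-3-methoxy-2,5-di(1H-indol-3-yl)-6-(3-methylbut-2-en-1-ylidene)cyclohexa-2,4-dien-1-one | O=C1/C(=C\C=C(C)C)C(c2c[nH]c3ccccc23)=C(O)C(OC)=C1c1c[nH]c2ccccc12 | intermediate
10 | kumbicin C, 5,8-di(1H-indol-3-yl)-7-methoxy-2,2-dimethyl-2H-chromen-6-ol (achiral) | COc1c(O)c(-c2c[nH]c3ccccc23)c2c(c1-c1c[nH]c3ccccc13)OC(C)(C)C=C2 | target

**Totals**
Total step count: 3. Longest linear sequence: 3 steps (1 → 4 → 8 → 10).

**Steps most likely to fail** (ranked: step 2, then step 1, then step 3)

Step 1 (risk: some meta, 2,6-bis-indolyl isomer in the bromanil condensation, or a crude mixture that does not carry cleanly through the methoxide stage). The fallback sets out from compound 2 and comes back to the route at compound 4. It uses purchased 2,5-dichloro-1,4-benzoquinone (O=C1C=C(Cl)C(=O)C=C1Cl), whose chlorines block C2 and C5 so that acid-promoted conjugate addition can only occur at C3 and C6. Indole (1 equiv) with catalytic conc. HCl in THF at rt gives 2,5-dichloro-3-(1H-indol-3-yl)benzene-1,4-diol F1. DDQ oxidises it to 2,5-dichloro-3-(1H-indol-3-yl)-1,4-benzoquinone F2. A second equivalent of indole in AcOH adds at the only free position to give 2,5-dichloro-3,6-di(1H-indol-3-yl)benzene-1,4-diol F3. DDQ converts this to 2,5-dichloro-3,6-di(1H-indol-3-yl)-1,4-benzoquinone F4. NaOMe in MeOH then displaces both chlorides to give 4. The regiochemistry is unambiguous, at the cost of two extra isolations.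

Step 2 (risk: no carbonyl addition to the doubly donor-substituted quinone, [3,3] shift to the indolyl-bearing carbon, reverse-prenyl product, or double exchange). The fallback sets out from compound 4 and comes back at compound 8, breaking the symmetry by a self-limiting hydrolysis instead. NaOH (1.1 equiv) in aqueous THF at rt cleaves one vinylogous ester; the resulting vinylogous carboxylate resists a second attack. Acidification gives 2-hydroxy-5-methoxy-3,6-di(1H-indol-3-yl)-1,4-benzoquinone F5. PhNTf2 and Et3N in CH2Cl2 convert the acidic OH selectively into the vinylogous acyl triflate 2-methoxy-3,6-di(1H-indol-3-yl)-5-{[(trifluoromethyl)sulfonyl]oxy}-1,4-benzoquinone F6. Stille coupling of F6 with stannane 5 (Pd2(dba)3, AsPh3, NMP, 50 °C) gives 8; reductive elimination from the allylpalladium intermediate at the less hindered terminus gives the linear prenyl group.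

Step 3 (risk: the quinone methide is diverted, or pyridine demethylates the vinylogous ester before cyclisation). The fallback sets out from compound 8 and comes back at compound 10, closing the ring by an ionic route at the hydroquinone level. Na2S2O4 in EtOAc/water reduces 8 to 2-methoxy-3,6-di(1H-indol-3-yl)-5-(3-methylbut-2-en-1-yl)benzene-1,4-diol F7. N-(phenylselanyl)phthalimide with catalytic camphorsulfonic acid in CH2Cl2 at 0 °C effects 6-endo selenoetherification: the only hydroxyl ortho to the side chain attacks the tertiary carbon. This gives 5,8-di(1H-indol-3-yl)-7-methoxy-2,2-dimethyl-3-(phenylselanyl)-3,4-dihydro-2H-chromen-6-ol F8. H2O2 with pyridine in THF at 0 °C gives the selenoxide 5,8-di(1H-indol-3-yl)-7-methoxy-2,2-dimethyl-3-(phenylseleninyl)-3,4-dihydro-2H-chromen-6-ol F9. On warming to rt, F9 undergoes syn-elimination toward C4, the only carbon with β-hydrogens, to give 10.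

**Further compounds**
F1 | step 1 | 2,5-dichloro-3-(1H-indol-3-yl)benzene-1,4-diol | Oc1cc(Cl)c(O)c(-c2c[nH]c3ccccc23)c1Cl
F2 | step 1 | 2,5-dichloro-3-(1H-indol-3-yl)cyclohexa-2,5-diene-1,4-dione | O=C1C=C(Cl)C(=O)C(c2c[nH]c3ccccc23)=C1Cl
F3 | step 1 | 2,5-dichloro-3,6-di(1H-indol-3-yl)benzene-1,4-diol | Oc1c(Cl)c(-c2c[nH]c3ccccc23)c(O)c(Cl)c1-c1c[nH]c2ccccc12
F4 | step 1 | 2,5-dichloro-3,6-di(1H-indol-3-yl)cyclohexa-2,5-diene-1,4-dione | O=C1C(Cl)=C(c2c[nH]c3ccccc23)C(=O)C(Cl)=C1c1c[nH]c2ccccc12
F5 | step 2 | 2-hydroxy-5-methoxy-3,6-di(1H-indol-3-yl)cyclohexa-2,5-diene-1,4-dione | O=C1C(O)=C(c2c[nH]c3ccccc23)C(=O)C(OC)=C1c1c[nH]c2ccccc12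
F6 | step 2 | 2-methoxy-3,6-di(1H-indol-3-yl)-5-{[(trifluoromethyl)sulfonyl]oxy}cyclohexa-2,5-diene-1,4-dione | O=C1C(OS(=O)(=O)C(F)(F)F)=C(c2c[nH]c3ccccc23)C(=O)C(OC)=C1c1c[nH]c2ccccc12
F7 | step 3 | 2-methoxy-3,6-di(1H-indol-3-yl)-5-(3-methylbut-2-en-1-yl)benzene-1,4-diol | COc1c(O)c(-c2c[nH]c3ccccc23)c(CC=C(C)C)c(O)c1-c1c[nH]c2ccccc12
F8 | step 3 | 5,8-di(1H-indol-3-yl)-7-methoxy-2,2-dimethyl-3-(phenylselanyl)-3,4-dihydro-2H-chromen-6-ol (racemic) | COc1c(O)c(-c2c[nH]c3ccccc23)c2c(c1-c1c[nH]c3ccccc13)OC(C)(C)C([Se]c1ccccc1)C2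
F9 | step 3 | 5,8-di(1H-indol-3-yl)-7-methoxy-2,2-dimethyl-3-(phenylseleninyl)-3,4-dihydro-2H-chromen-6-ol (racemic) | COc1c(O)c(-c2c[nH]c3ccccc23)c2c(c1-c1c[nH]c3ccccc13)OC(C)(C)C([Se](=O)c1ccccc1)C2
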